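The route rests on disconnecting C10–C11 of the cyclohexenone ring (C1, C10–C14), the bond that joins the ring-fusion carbon to the acetoxy-bearing quaternary carbon. The key step exploits the β-hydroxy-carbonyl relationship O11–C11–C10–C9 together with the C11/C12 dioxygenation: a D-proline-catalysed 6-enolexo aldolisation closes the ring and sets C10 and C11 in one operation, relayed from C1 (set by organocatalysis). Its precursor is an acyclic keto aldehyde carrying a 1,2-dione. The lactone carbons C7, C8, C17 and C19 come from (S)-malic acid; the ten-membered ring is closed by a Nozaki–Hiyama–Kishi reaction at C6–C7, and the epoxide is added last.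

Key step: step 12

Remark: locants C1–C20 are the briarane locants of the target (C1 quaternary carbon with methyl C15, C5=C6 alkene with C16, lactone C7–O–C19, C17 with methyl C18, C11 with methyl C20).
Assumption: the (R)-prolinamide of step 3 is taken to give (S)-C1 by analogy with proline-type enamine catalysis (E-enamine, acceptor held on the face of the N–H donor); if the sense proves opposite, the (S)-catalyst is used.

Step 1
Reactants: 1 3,3-dimethoxybutan-2-one
Product: 2 4,4-dimethoxypent-1-en-3-one
Conditions: 37% aq. CH2O, diisopropylammonium trifluoroacetate (cat.), THF, 65 °C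
Reagents that add atoms: formaldehyde C=O
Why: α-Methylenation (Mannich condensation–elimination) at the only enolisable position, the acetyl methyl group, since the other α-carbon is the fully substituted ketal carbon; no stereocentre is formed.

Step 2
Reactants: 3 3-methyloxolan-2-one (racemic)
Product: 4 3-methyloxolan-2-ol
Conditions: iBu2AlH, CH2Cl2, −78 °C
Reagents that add atoms: none
Why: Partial hydride reduction of the lactone to the lactol, the tetrahedral aluminate being stable at low temperature; the stereocentres are irrelevant because C1 becomes planar in the enamine of step 3.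

Step 3
Reactants: 4 3-methyloxolan-2-ol; 2 4,4-dimethoxypent-1-en-3-one
Product: 5 (3S)-3-(4,4-dimethoxy-3-oxopentyl)-3-methyloxolan-2-ol
Conditions: (R)-N-(4-dodecylphenylsulfonyl)pyrrolidine-2-carboxamide (20 mol%), ClCH2CH2Cl, rt
Reagents that add atoms: none
Why: Enamine-catalysed Michael addition of an α-branched aldehyde (open form of 4) to the vinyl ketone creates the all-carbon quaternary centre C1; both enantiomers of 4 converge on one E-enamine and the sulfonamide N–H should hold the enone on one face, setting C1 as S.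

Step 4
Reactants: 6 methyl prop-2-ynoate
Product: 7 methyl (Z)-2-(hydroxymethyl)-3-iodoprop-2-enoate
Conditions: MgI2, (CH2O)n, CH2Cl2, 0 °C
Reagents that add atoms: formaldehyde C=O; magnesium diiodide [Mg+2].[I-].[I-]
Why: β-Iodo Morita–Baylis–Hillman reaction, in which iodide adds to the alkynoate and the magnesium allenolate is trapped by formaldehyde; it should leave iodine cis to the ester (Z), the geometry needed for the cis ring junction C4–C5=C6–C7.

Step 5
Reactants: 7 methyl (Z)-2-(hydroxymethyl)-3-iodoprop-2-enoate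
Product: 8 tert-butyldiphenylsilyl ether of 7
Conditions: tBuPh2SiCl, imidazole, CH2Cl2, 0 °C → rt
Reagents that add atoms: tert-butyl(chloro)diphenylsilane CC(C)(C)[Si](Cl)(c1ccccc1)c1ccccc1
Why: Silylation of the primary allylic alcohol (imidazole-assisted substitution at silicon) gives a silyl ether that should survive the later basic, acidic and reducing steps.

Step 6
Reactants: 8 tert-butyldiphenylsilyl ether of 7
Product: 9 (E)-2-{[(tert-butyldiphenylsilyl)oxy]methyl}-3-iodoprop-2-en-1-ol
Conditions: iBu2AlH, CH2Cl2, −78 °C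
Reagents that add atoms: none
Why: Hydride reduction of the conjugated ester to the allylic alcohol, which should leave the vinyl iodide and its geometry untouched at −78 °C.

Step 7
Reactants: 9 (E)-2-{[(tert-butyldiphenylsilyl)oxy]methyl}-3-iodoprop-2-en-1-ol
Product: 10 (Z)-{[2-(bromomethyl)-3-iodoprop-2-en-1-yl]oxy}(tert-butyl)diphenylsilane
Conditions: CBr4, PPh3, CH2Cl2, 0 °C
Reagents that add atoms: tetrabromomethane BrC(Br)(Br)Br
Why: Appel reaction converts the primary allylic alcohol into the bromide by SN2 displacement of the alkoxyphosphonium ion without allylic shift.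

Step 8
Reactants: 10 (Z)-{[2-(bromomethyl)-3-iodoprop-2-en-1-yl]oxy}(tert-butyl)diphenylsilane; 11 5-(methylsulfonyl)-1-phenyl-1H-tetrazole
Product: 12 5-{[(E)-3-{[(tert-butyldiphenylsilyl)oxy]methyl}-4-iodobut-3-en-1-yl]sulfonyl}-1-phenyl-1H-tetrazole
Conditions: LiN(SiMe3)2 added to 10 + 11, THF, −78 °C
Reagents that add atoms: none
Why: SN2 alkylation of the α-sulfonyl carbanion of 11 by the primary allylic bromide, run with the electrophile present so that self-condensation of the metalated sulfone is avoided; the alkene geometry is retained.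

Step 9
Reactants: 5 (3S)-3-(4,4-dimethoxy-3-oxopentyl)-3-methyloxolan-2-ol; 12 phenyltetrazolyl sulfone
Product: 13 (6S,7E,10E)-hydroxy keto ketal
Conditions: KN(SiMe3)2, DME, −60 °C → rt
Reagents that add atoms: none
Why: Julia–Kocienski olefination of the aldehyde form of lactol 5 (opened by the first equivalent of base); the phenyltetrazolyl sulfone with a potassium counter-ion in DME and the α-quaternary aldehyde should give the E-C2=C3 alkene, while the hindered ketone next to the ketal is left alone.

Step 10
Reactants: 13 (6S,7E,10E)-hydroxy keto ketal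
Product: 14 (6S,7E,10E)-hydroxy 1,2-dione
Conditions: CF3CO2H/H2O (9:1), CH2Cl2, 0 °C
Reagents that add atoms: water O
Why: Acid-catalysed ketal hydrolysis unveils the 1,2-dione at the alcohol stage, before any enolisable aldehyde is present; the silyl ether and vinyl iodide should tolerate the short acid treatment.

Step 11
Reactants: 14 (6S,7E,10E)-hydroxy 1,2-dione
Product: 15 (3S,4E,7E)-keto aldehyde
Conditions: Dess–Martin periodinane, NaHCO3, CH2Cl2, 0 °C
Reagents that add atoms: none
Why: Dess–Martin oxidation of the primary alcohol to the aldehyde under buffered, non-enolising conditions, so that no premature aldol reaction occurs.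

Step 12
Reactants: 15 (3S,4E,7E)-keto aldehyde
Product: 17 (1R,2S,6R)-β-hydroxy aldehyde with the six-membered ring closed, via enamine 16 (not isolated)
Conditions: D-proline (30 mol%), DMSO, rt
Reagents that add atoms: none
Why: D-Proline condenses selectively with the only aldehyde of 15 to give E-enamine 16, whose carbon C10 adds to the acetyl carbonyl C11 of the 1,2-dione while the carboxylic acid protonates the developing alkoxide, and hydrolysis of the iminium ion releases 17 and the catalyst. The closest known reaction type is the amine-catalysed intramolecular (enolexo) aldolisation of keto aldehydes, here with a 1,2-diketone as the activated acceptor. The ring C1–C10–C11–C12–C13–C14 closes in the 6-enolexo-exo-trig mode through a chair in which the enamine and the carbonyl oxygen are both equatorial. C10 is set by the catalyst, which delivers the ketone to one enamine face (with D-proline, C9 ends cis to methyl C15 of the pre-set quaternary C1), and C11 follows from the anti arrangement of that chair (OH trans to CHO, methyl C20 axial). The step needs aldehyde-only enamine formation (secured by the much faster condensation of the unhindered aldehyde), attack at C11 and not C12 (secured by the six-membered chair and the lower hindrance of the acetyl carbonyl against the five-ring alternative), and catalyst over substrate control (plausible because C1 carries two groups of similar size, methyl and alkenyl).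

Step 13
Reactants: 17 (1R,2S,6R)-β-hydroxy aldehyde
Product: 18 11-O-triethylsilyl ether of 17
Conditions: Et3SiOTf, 2,6-lutidine, CH2Cl2, −78 → 0 °C
Reagents that add atoms: triethylsilyl trifluoromethanesulfonate CC[Si](CC)(CC)OS(=O)(=O)C(F)(F)F
Why: O-Silylation of the tertiary α-ketol with a silyl triflate and a hindered pyridine base blocks retro-aldol cleavage in the next, basic step; 2,6-lutidine should not enolise the aldehyde.

Step 14
Reactants: 19 dimethyl (S)-malate
Product: 20 dimethyl (2S,3R)-2-hydroxy-3-methylbutanedioate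
Conditions: LiN(iPr)2 (2.2 equiv), THF, −78 → −20 °C; MeI, −78 °C → rt
Reagents that add atoms: iodomethane CI
Why: Fráter–Seebach alkylation, in which the chelated alkoxide enolate dianion is methylated anti to the C–O bond; this sets C17.

Step 15
Reactants: 20 dimethyl (2S,3R)-2-hydroxy-3-methylbutanedioate
Product: 21 (2S,3R)-2-hydroxy-3-methylbutanedioic acid
Conditions: LiOH, THF/H2O, 0 °C → rt; then 1 M HCl
Reagents that add atoms: lithium hydroxide [Li+].[OH-]
Why: Saponification of both methyl esters with hydroxide at low temperature, where the carboxylate-flanked stereocentres should not epimerise.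

Step 16
Reactants: 21 (2S,3R)-2-hydroxy-3-methylbutanedioic acid
Product: 22 (2R)-2-[(2S,4S)-2-tert-butyl-5-oxo-1,3-dioxolan-4-yl]propanoic acid
Conditions: tBuCHO, p-toluenesulfonic acid (cat.), H2SO4 (cat.), pentane, reflux, water separator
Reagents that add atoms: pivalaldehyde CC(C)(C)C=O
Why: Acid-catalysed acetalisation of the α-hydroxy acid unit gives the five-membered dioxolanone as its thermodynamic cis isomer; the acetal carbon now stores the configuration of C8 (self-regeneration of stereocentres).

Step 17
Reactants: 22 dioxolanone acid; 18 11-O-triethylsilyl aldehyde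
Product: 24 9,11-bis-O-triethylsilyl dioxolanone acid, via hydroxy acid 23 (not isolated)
Conditions: 22 + LiN(SiMe3)2 (2 equiv), THF, −78 °C; then 18; then Et3SiOTf, −78 → −40 °C; aq. citric acid
Reagents that add atoms: triethylsilyl trifluoromethanesulfonate CC[Si](CC)(CC)OS(=O)(=O)C(F)(F)F
Why: Aldol addition of the dilithiated dioxolanone (carboxylate plus lactone enolate): the aldehyde enters trans to the tert-butyl group, regenerating C8 with retention, and a closed chair transition state with the ring-locked enolate (C17 cis to OLi) and the aldehyde residue equatorial should give 9R; the aldolate is silylated in the flask to stop retro-aldol cleavage and lactonisation of O9 onto C19.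

Step 18
Reactants: 24 9,11-bis-O-triethylsilyl dioxolanone acid
Product: 25 lactol acid (C7 and C12 epimer mixtures)
Conditions: iBu2AlH (3.5 equiv), CH2Cl2, −78 °C; aq. potassium sodium tartrate
Reagents that add atoms: none
Why: Partial reduction of the dioxolanone, an activated acylal-type lactone, to the lactol at −78 °C; the aluminium carboxylate is inert, and the C12 ketone is reduced as well, which is accepted because step 21 reoxidises it.

Step 19
Reactants: 25 lactol acid
Product: 26 lactol methyl ester
Conditions: Me3SiCHN2, MeOH/toluene, 0 °C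
Reagents that add atoms: (trimethylsilyl)diazomethane C[Si](C)(C)C=[N+]=[N-]
Why: Esterification of the carboxylic acid by the diazoalkane (protonation, then SN2 methyl transfer) leaves the lactol and alcohols unalkylated and provides the ester needed for the lactonisation of step 20.

Step 20
Reactants: 26 lactol methyl ester
Product: 29 ten-membered ring lactone, via hydroxy aldehyde 27 (not isolated), via hydroxy ester 28 (not isolated)
Conditions: CrCl2 (20 equiv), NiCl2 (cat.), DMSO/THF, rt, 2 mM; then pyridinium p-toluenesulfonate (cat.), CH2Cl2, rt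
Reagents that add atoms: none
Why: Nozaki–Hiyama–Kishi macrocyclisation: the lactol releases pivalaldehyde and α-hydroxy aldehyde 27, the vinyl iodide adds oxidatively to zerovalent nickel and is transmetalated to a vinylchromium species that adds to C7, closing the ten-membered ring with retention of the C5=C6 geometry, and the C7 alcohol of 28 then lactonises onto the C19 ester; 7S should follow from Felkin–Anh addition anti to the C8–O bond with the tether-bearing C9 in the inside position.

Step 21
Reactants: 29 ten-membered ring lactone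
Product: 30 C13=C14 enone
Conditions: 2-iodoxybenzoic acid (IBX, 4 equiv), DMSO/fluorobenzene, 70 °C
Reagents that add atoms: none
Why: IBX oxidises the C12 alcohol to the ketone and then dehydrogenates it through its enol to the enone; C11 is quaternary, so unsaturation can only form on the C13 side.

Step 22
Reactants: 30 C13=C14 enone
Product: 31 tetraol
Conditions: HF·pyridine, pyridine, THF, 0 °C → rt
Reagents that add atoms: none
Why: Fluoride-mediated cleavage of the three silyl ethers under buffered conditions that should leave the β-hydroxy lactone and the enone untouched.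

Step 23
Reactants: 31 tetraol
Product: 32 9,11,16-triacetate with free 8-OH
Conditions: Ac2O, pyridine, 4-(dimethylamino)pyridine (cat.), CH2Cl2, 0 °C → rt
Reagents that add atoms: acetic anhydride CC(=O)OC(C)=O
Why: Nucleophile-catalysed acetylation: the primary C16 and secondary C9 hydroxyls should react fast and the tertiary α-ketol at C11 more slowly, while the C8 hydroxyl, flanked by three branched carbons and hydrogen-bonded to the lactone carbonyl, should stay free.

Step 24
Reactants: 32 9,11,16-triacetate with free 8-OH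
Product: 33 CNP0226792.2 (target)
Conditions: 3-chloroperbenzoic acid, NaHCO3, CH2Cl2, 0 °C
Reagents that add atoms: 3-chloroperbenzoic acid OOC(=O)c1cccc(Cl)c1
Why: Prilezhaev epoxidation of the E-C2=C3 alkene, the only electron-rich one (the enone and the C5=C6 alkene with two allylic acyloxy groups are deactivated); the alkene lies perpendicular to the mean plane of the ten-membered ring, so the peracid should attack its outer face and give the trans-2R,3R epoxide.

Compound list

1 | 3,3-dimethoxybutan-2-one | CC(=O)C(C)(OC)OC | starting material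
2 | 4,4-dimethoxypent-1-en-3-one | C=CC(=O)C(C)(OC)OC | intermediate
3 | 3-methyloxolan-2-one (α-methyl-γ-butyrolactone, racemic) | CC1CCOC1=O | starting material
4 | 3-methyloxolan-2-ol (lactol, mixture of stereoisomers) | CC1CCOC1O | intermediate
5 | (3S)-3-(4,4-dimethoxy-3-oxopentyl)-3-methyloxolan-2-ol (lactol of the C1-quaternary aldehyde, both anomers) | OC1OCC[C@]1(C)CCC(=O)C(C)(OC)OC | intermediate
6 | methyl prop-2-ynoate | C#CC(=O)OC | starting material
7 | methyl (Z)-2-(hydroxymethyl)-3-iodoprop-2-enoate | OC/C(=C/I)C(=O)OC | intermediate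
8 | methyl (Z)-2-{[(tert-butyldiphenylsilyl)oxy]methyl}-3-iodoprop-2-enoate | CC(C)(C)[Si](c1ccccc1)(c1ccccc1)OC/C(=C/I)C(=O)OC | intermediate
9 | (E)-2-{[(tert-butyldiphenylsilyl)oxy]methyl}-3-iodoprop-2-en-1-ol | CC(C)(C)[Si](c1ccccc1)(c1ccccc1)OC/C(=C/I)CO | intermediate
10 | (Z)-{[2-(bromomethyl)-3-iodoprop-2-en-1-yl]oxy}(tert-butyl)diphenylsilane | CC(C)(C)[Si](c1ccccc1)(c1ccccc1)OC/C(=C/I)CBr | intermediate
11 | 5-(methylsulfonyl)-1-phenyl-1H-tetrazole | CS(=O)(=O)c1nnnn1-c1ccccc1 | starting material
12 | 5-{[(E)-3-{[(tert-butyldiphenylsilyl)oxy]methyl}-4-iodobut-3-en-1-yl]sulfonyl}-1-phenyl-1H-tetrazole | CC(C)(C)[Si](c1ccccc1)(c1ccccc1)OC/C(=C/I)CCS(=O)(=O)c1nnnn1-c1ccccc1 | intermediate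
13 | (6S,7E,10E)-10-{[(tert-butyldiphenylsilyl)oxy]methyl}-6-(2-hydroxyethyl)-11-iodo-2,2-dimethoxy-6-methylundeca-7,10-dien-3-one | OCC[C@](C)(CCC(=O)C(C)(OC)OC)/C=C/C/C(CO[Si](c1ccccc1)(c1ccccc1)C(C)(C)C)=C\I | intermediate
14 | (6S,7E,10E)-10-{[(tert-butyldiphenylsilyl)oxy]methyl}-6-(2-hydroxyethyl)-11-iodo-6-methylundeca-7,10-diene-2,3-dione | OCC[C@](C)(CCC(=O)C(C)=O)/C=C/C/C(CO[Si](c1ccccc1)(c1ccccc1)C(C)(C)C)=C\I | intermediate
15 | (3S,4E,7E)-7-{[(tert-butyldiphenylsilyl)oxy]methyl}-3-(3,4-dioxopentyl)-8-iodo-3-methylocta-4,7-dienal | O=CC[C@](C)(CCC(=O)C(C)=O)/C=C/C/C(CO[Si](c1ccccc1)(c1ccccc1)C(C)(C)C)=C\I | intermediate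
16 | D-proline E-enamine of 15 (N–C9=C10) | OC(=O)[C@H]1CCCN1/C=C/[C@](C)(CCC(=O)C(C)=O)/C=C/C/C(CO[Si](c2ccccc2)(c2ccccc2)C(C)(C)C)=C\I | intermediate (not isolated)
17 | (1R,2S,6R)-6-[(1E,4E)-4-{[(tert-butyldiphenylsilyl)oxy]methyl}-5-iodopenta-1,4-dien-1-yl]-2-hydroxy-2,6-dimethyl-3-oxocyclohexane-1-carbaldehyde | O=C[C@H]1[C@](C)(O)C(=O)CC[C@]1(C)/C=C/C/C(CO[Si](c1ccccc1)(c1ccccc1)C(C)(C)C)=C\I | intermediate
18 | triethylsilyl ether of 17 at the tertiary hydroxyl (11-OSiEt3) | O=C[C@H]1[C@](C)(O[Si](CC)(CC)CC)C(=O)CC[C@]1(C)/C=C/C/C(CO[Si](c1ccccc1)(c1ccccc1)C(C)(C)C)=C\I | intermediate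
19 | dimethyl (S)-malate | COC(=O)C[C@H](O)C(=O)OC | starting material
20 | dimethyl (2S,3R)-2-hydroxy-3-methylbutanedioate | COC(=O)[C@H](C)[C@H](O)C(=O)OC | intermediate
21 | (2S,3R)-2-hydroxy-3-methylbutanedioic acid | OC(=O)[C@H](C)[C@H](O)C(O)=O | intermediate
22 | (2R)-2-[(2S,4S)-2-tert-butyl-5-oxo-1,3-dioxolan-4-yl]propanoic acid | OC(=O)[C@H](C)[C@@H]1O[C@H](C(C)(C)C)OC1=O | intermediate
23 | aldol hydroxy acid: dioxolanone C8 bonded to C9 (9-OH free, 11-OSiEt3, 12-ketone, C19 acid; C1, C8, C9, C10, C11, C17 as in the target) | OC(=O)[C@H](C)[C@@]1(O[C@H](C(C)(C)C)OC1=O)[C@H](O)[C@H]2[C@](C)(O[Si](CC)(CC)CC)C(=O)CC[C@]2(C)/C=C/C/C(CO[Si](c3ccccc3)(c3ccccc3)C(C)(C)C)=C\I | intermediate (not isolated)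
24 | 9-O-triethylsilyl ether of 23 (9,11-bis-OSiEt3 dioxolanone acid) | OC(=O)[C@H](C)[C@@]1(O[C@H](C(C)(C)C)OC1=O)[C@H](O[Si](CC)(CC)CC)[C@H]2[C@](C)(O[Si](CC)(CC)CC)C(=O)CC[C@]2(C)/C=C/C/C(CO[Si](c3ccccc3)(c3ccccc3)C(C)(C)C)=C\I | intermediate
25 | lactol acid: dioxolanone carbonyl C7 reduced to the hemiacetal, 12-OH (epimer mixtures at C7 and C12) | OC(=O)[C@H](C)[C@@]1(O[C@H](C(C)(C)C)OC1O)[C@H](O[Si](CC)(CC)CC)[C@H]2[C@](C)(O[Si](CC)(CC)CC)C(O)CC[C@]2(C)/C=C/C/C(CO[Si](c3ccccc3)(c3ccccc3)C(C)(C)C)=C\I | intermediate
26 | methyl ester of 25 | COC(=O)[C@H](C)[C@@]1(O[C@H](C(C)(C)C)OC1O)[C@H](O[Si](CC)(CC)CC)[C@H]2[C@](C)(O[Si](CC)(CC)CC)C(O)CC[C@]2(C)/C=C/C/C(CO[Si](c3ccccc3)(c3ccccc3)C(C)(C)C)=C\I | intermediate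
27 | α-hydroxy aldehyde (C7 aldehyde, 8-OH, C19 methyl ester, vinyl iodide; 12-OH epimer mixture) | COC(=O)[C@H](C)[C@](O)(C=O)[C@H](O[Si](CC)(CC)CC)[C@H]1[C@](C)(O[Si](CC)(CC)CC)C(O)CC[C@]1(C)/C=C/C/C(CO[Si](c2ccccc2)(c2ccccc2)C(C)(C)C)=C\I | intermediate (not isolated)
28 | ten-membered ring hydroxy ester (7-OH, 8-OH, C19 methyl ester; 12-OH epimer mixture) | CC(C)(C)[Si](c1ccccc1)(c1ccccc1)OC/C1=C/[C@H](O)[C@@](O)([C@@H](C)C(=O)OC)[C@H](O[Si](CC)(CC)CC)[C@@H]2[C@](C)(CCC(O)[C@@]2(C)O[Si](CC)(CC)CC)/C=C/C1 | intermediate (not isolated)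
29 | ten-membered ring lactone (briarane skeleton; E-C2=C3; 8-OH; 9,11-bis-OSiEt3; 12-OH epimer mixture; 16-OSitBuPh2; C1, C7, C8, C9, C10, C11, C17 as in the target) | CC(C)(C)[Si](c1ccccc1)(c1ccccc1)OC/C1=C/[C@@H]2OC(=O)[C@H](C)[C@@]2(O)[C@H](O[Si](CC)(CC)CC)[C@@H]2[C@](C)(CCC(O)[C@@]2(C)O[Si](CC)(CC)CC)/C=C/C1 | intermediate
30 | 12-oxo-13,14-ene derivative of 29 | CC(C)(C)[Si](c1ccccc1)(c1ccccc1)OC/C1=C/[C@@H]2OC(=O)[C@H](C)[C@@]2(O)[C@H](O[Si](CC)(CC)CC)[C@@H]2[C@](C)(C=CC(=O)[C@@]2(C)O[Si](CC)(CC)CC)/C=C/C1 | intermediate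
31 | 8,9,11,16-tetraol (2,3-deoxy-tri-O-deacetyl target) | OC/C1=C/[C@@H]2OC(=O)[C@H](C)[C@@]2(O)[C@H](O)[C@@H]2[C@](C)(C=CC(=O)[C@@]2(C)O)/C=C/C1 | intermediate
32 | 9,11,16-triacetate with E-C2=C3 alkene (2,3-deoxy target) | CC(=O)OC/C1=C/[C@@H]2OC(=O)[C@H](C)[C@@]2(O)[C@H](OC(C)=O)[C@@H]2[C@](C)(C=CC(=O)[C@@]2(C)OC(C)=O)/C=C/C1 | intermediate
33 | CNP0226792.2 | CC(=O)OC/C1=C/[C@@H]2OC(=O)[C@H](C)[C@@]2(O)[C@H](OC(C)=O)[C@@H]2[C@](C)(C=CC(=O)[C@@]2(C)OC(C)=O)[C@H]2O[C@@H]2C1 | target

Total step count: 24.
Longest linear sequence: 18 steps (from 6: steps 4–13 and 17–24).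

Steps most likely to fail

1. Step 20. The vinylchromium addition may take place on the other face of the C7 aldehyde within the forming ring, and intermolecular coupling may compete with ring closure. Fallback: from 26 the chromium-mediated closure is run without the acid treatment, so that the hydroxy ester is isolated. If it is mainly the C7-epimeric hydroxy ester F1, its allylic C7 alcohol is oxidised selectively with MnO2 (CH2Cl2, rt) to enone F2. Chelation-controlled reduction with Zn(BH4)2 (Et2O, −20 °C; zinc bridges O7 and O8, hydride enters anti to the C9 branch) should then give 28, which lactonises with pyridinium p-toluenesulfonate and rejoins the route at 29.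

2. Step 17. Addition to the doubly neopentylic aldehyde may be slow, so that proton transfer and retro-aldol cleavage of the lithium aldolate compete. Fallback: from 22, double deprotonation (LiN(SiMe3)2, THF, −78 °C) and trapping with Me3SiCl gives bis(trimethylsilyl) ketene acetal F3. Its Mukaiyama aldol addition to 18 (Me3SiOTf cat., CH2Cl2, −78 °C; then aq. citric acid) goes through an open, Lewis-acid-activated transition state without a basic aldolate and should give hydroxy acid 23, still trans to the tert-butyl group at C8. Silylation (Et3SiOTf, 2,6-lutidine) rejoins the route at 24.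

3. Step 24. The peracid may attack the other face of the C2=C3 alkene. Fallback: from 32, N-bromosuccinimide in aqueous 1,2-dimethoxyethane forms the bromonium ion on that same exposed face, and water opens it anti at the less hindered C3 to give bromohydrin F4. K2CO3 in acetone closes the epoxide with inversion at C2, which places the oxygen on the opposite face and rejoins the route at 33.

Further compounds

F1 | step 20 | C7-epimeric ten-membered ring hydroxy ester (7-epi-28) | CC(C)(C)[Si](c1ccccc1)(c1ccccc1)OC/C1=C/[C@@H](O)[C@@](O)([C@@H](C)C(=O)OC)[C@H](O[Si](CC)(CC)CC)[C@@H]2[C@](C)(CCC(O)[C@@]2(C)O[Si](CC)(CC)CC)/C=C/C1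
F2 | step 20 | C7 enone of the ten-membered ring hydroxy ester (7-oxo, 8-OH) | CC(C)(C)[Si](c1ccccc1)(c1ccccc1)OC/C1=C/C(=O)[C@@](O)([C@@H](C)C(=O)OC)[C@H](O[Si](CC)(CC)CC)[C@@H]2[C@](C)(CCC(O)[C@@]2(C)O[Si](CC)(CC)CC)/C=C/C1
F3 | step 17 | trimethylsilyl (2R)-2-[(2S)-2-tert-butyl-5-(trimethylsilyloxy)-1,3-dioxol-4-yl]propanoate | C[Si](C)(C)OC(=O)[C@H](C)C1=C(O[Si](C)(C)C)O[C@@H](C(C)(C)C)O1
F4 | step 24 | bromohydrin of 32 (2-bromo, 3-hydroxy, anti) | CC(=O)OC/C1=C/[C@@H]2OC(=O)[C@H](C)[C@@]2(O)[C@H](OC(C)=O)[C@@H]2[C@](C)(C=CC(=O)[C@@]2(C)OC(C)=O)[C@H](Br)[C@H](O)C1
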